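**Retrosynthetic overview**

1. The target comes from the 1-hydroxy furofuran by acetylation of the tertiary bridgehead alcohol and a late O-debenzylation. Rings A and B are closed together, last, by acid-promoted double cyclodehydration of an open pentaol through its two benzylic cations (aryl groups end up exo), so only the acetoxy bridgehead carbon (C1) and the bridgehead CH (C5) must be carried through.
2. The pentaol comes from LiAlH4 reduction of an α-aroyl-α-hydroxy-γ-lactone. Its quaternary carbinol (C1) comes from C-acylation of a trans-γ-aryl paraconate lactone with 4-benzyloxy-3-methoxybenzoyl chloride, then enolate hydroxylation anti to the ester (C5 controls C1).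
3. Key disconnection, C5–C6 of that lactone: veratraldehyde reacts as an acyl anion (Breslow intermediate, Stetter addition) with dimethyl fumarate, joining two electrophilic carbons. The stereolabile keto diester is reduced in the same flask under dynamic kinetic resolution, which sets C6 and C5 and closes the lactone.
4. Ring order: the γ-lactone (carbon frame of ring B) first; it is opened by hydride; rings B and A then form together at the end.

Assumption: core atoms carry the 3,7-dioxabicyclo[3.3.0]octane numbering of the target (C1 acetoxy bridgehead, C2 guaiacyl CH, C5 bridgehead CH, C6 veratryl CH; ring A holds O3, ring B holds O7).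

**Route**

Step 1
Reactants: 1 3,4-dimethoxybenzaldehyde; 2 dimethyl (E)-but-2-enedioate (dimethyl fumarate)
Product: 5 methyl (2S,3S)-2-(3,4-dimethoxyphenyl)-5-oxotetrahydrofuran-3-carboxylate (trans), via racemic aroylsuccinate 3 (not isolated), via syn-hydroxy diester 4 (not isolated)
Conditions: 3-benzyl-5-(2-hydroxyethyl)-4-methylthiazolium chloride (20 mol%), Et3N, DMF, 70 °C; then RuCl(p-cymene)[(S,S)-TsNCH(Ph)CH(Ph)NH2] (1 mol%), HCO2H/Et3N (5:2), 40 °C; then p-TsOH·H2O (cat.), PhMe, 60 °C
Reagents that add atoms: none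
Why: Proposed new method: a Stetter reaction relayed in one flask into a Noyori–Ikariya transfer hydrogenation with dynamic kinetic resolution and lactonization — the thiazol-2-ylidene turns 1 into its Breslow intermediate (acyl anion equivalent), which adds to the electrophilic alkene carbon of 2 to make the C5–C6 bond; the α-carbon of keto diester 3 racemises through its enol while the (S,S)-ruthenium hydride reduces the aryl ketone from one face (S carbinol, the acetophenone sense) and selects the enantiomer of 3 that gives syn ester 4, which acid closes to the trans-lactone; both reactions are known separately (Stetter addition of aromatic aldehydes to fumarates; transfer-hydrogenation DKR of α-substituted β-keto esters), the carbene is protonated once formic acid is added, and only the one-pot relay is new.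

Step 2
Reactants: 6 4-(benzyloxy)-3-methoxybenzoic acid
Product: 7 4-(benzyloxy)-3-methoxybenzoyl chloride
Conditions: (COCl)2, HCONMe2 (cat.), CH2Cl2, 0 °C → rt
Reagents that add atoms: oxalyl chloride, O=C(Cl)C(=O)Cl
Why: Acid chloride formation through the Vilsmeier-type chloroiminium salt is near quantitative, leaves the benzyl ether intact and involves no stereocentre.

Step 3
Reactants: 5 methyl (2S,3S)-2-(3,4-dimethoxyphenyl)-5-oxotetrahydrofuran-3-carboxylate; 7 4-(benzyloxy)-3-methoxybenzoyl chloride
Product: 9 methyl (2S,3R,4R)-4-[4-(benzyloxy)-3-methoxybenzoyl]-2-(3,4-dimethoxyphenyl)-4-hydroxy-5-oxotetrahydrofuran-3-carboxylate, via aroyl lactone 8 (not isolated)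
Conditions: LiN(SiMe3)2 (1.1 equiv), THF, −78 °C; 7; LiN(SiMe3)2 (1.2 equiv); then 2-(benzenesulfonyl)-3-phenyloxaziridine, −78 → −20 °C; aq NH4Cl
Reagents that add atoms: 2-(benzenesulfonyl)-3-phenyloxaziridine, O=S(=O)(N1OC1c1ccccc1)c1ccccc1
Why: Crossed Claisen C-acylation followed by Davis enolate hydroxylation: the amide base removes the more acidic and less hindered lactone α-proton (not the ester α-CH, whose loss would open the ring), the enolate is acylated on carbon, the second portion of base regenerates the enolate of 8, and the oxaziridine delivers oxygen to the face opposite the neighbouring ester, so the new quaternary carbinol (4R, later C1) has OH cis to the aryl group and the aroyl group cis to the ester.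

Step 4
Reactants: 9 methyl (2S,3R,4R)-4-[4-(benzyloxy)-3-methoxybenzoyl]-2-(3,4-dimethoxyphenyl)-4-hydroxy-5-oxotetrahydrofuran-3-carboxylate
Product: 10 (2S,3R)-2-{[4-(benzyloxy)-3-methoxyphenyl](hydroxy)methyl}-3-[(S)-(3,4-dimethoxyphenyl)(hydroxy)methyl]butane-1,2,4-triol (both epimers at the newly formed benzylic carbinol)
Conditions: LiAlH4 (6 equiv), THF, 0 °C → rt; aq potassium sodium tartrate
Reagents that add atoms: none
Why: Exhaustive hydride reduction turns ketone, lactone and ester into the pentaol without touching the benzyl ether or the two stereocentres that matter (tertiary carbinol and its CH neighbour); the new benzylic carbinol forms as an epimer mixture that the next step erases.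

Step 5
Reactants: 10 the pentaol from step 4
Product: 11 (1S,2R,5R,6S)-2-[4-(benzyloxy)-3-methoxyphenyl]-6-(3,4-dimethoxyphenyl)-3,7-dioxabicyclo[3.3.0]octan-1-ol
Conditions: (+)-10-camphorsulfonic acid (10 mol%), CH2Cl2, 0 °C → rt
Reagents that add atoms: none
Why: Acid-catalysed double cyclodehydration (SN1 etherification through the two p-alkoxybenzyl cations, the classical furofuran lignan closure): each cation is trapped 5-exo by the primary hydroxyl placed 1,4 to it, the ring fusion can only be cis, and each aryl group takes the convex face trans to the other ring, which sets C2 (R) and C6 (S) whatever the carbinol configurations in 10.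

Step 6
Reactants: 11 the furofuranol from step 5
Product: 12 (1S,2R,5R,6S)-2-[4-(benzyloxy)-3-methoxyphenyl]-6-(3,4-dimethoxyphenyl)-3,7-dioxabicyclo[3.3.0]octan-1-yl acetate
Conditions: Ac2O, Et3N, 4-(dimethylamino)pyridine (0.3 equiv), CH2Cl2, 40 °C
Reagents that add atoms: acetic anhydride, CC(=O)OC(C)=O
Why: Nucleophilic-catalysis acylation (Steglich-type) acetylates the hindered tertiary bridgehead alcohol, the only free hydroxyl, with retention because no C–O bond at a stereocentre is broken.

Step 7
Reactants: 12 the benzyl-protected acetate from step 6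
Product: 13 (1S,2R,5R,6S)-6-(3,4-dimethoxyphenyl)-2-(4-hydroxy-3-methoxyphenyl)-3,7-dioxabicyclo[3.3.0]octan-1-yl acetate (CNP0107105.1)
Conditions: H2 (1 atm), Pd/C (10 wt%), EtOAc, rt
Reagents that add atoms: none
Why: Hydrogenolysis of the aryl benzyl ether in neutral ethyl acetate is much faster than cleavage of the cyclic benzylic ethers and leaves the tertiary acetate and all four stereocentres untouched.

**Compound list**

1 | 3,4-dimethoxybenzaldehyde | COc1ccc(C=O)cc1OC | starting material
2 | dimethyl (E)-but-2-enedioate | COC(=O)/C=C/C(=O)OC | starting material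
3 | dimethyl 2-(3,4-dimethoxybenzoyl)butanedioate (racemic, enolizable stereocentre) | COC(=O)CC(C(=O)OC)C(=O)c1ccc(OC)c(OC)c1 | intermediate
4 | dimethyl (2S)-2-[(S)-(3,4-dimethoxyphenyl)(hydroxy)methyl]butanedioate | COC(=O)C[C@H](C(=O)OC)[C@H](O)c1ccc(OC)c(OC)c1 | intermediate
5 | methyl (2S,3S)-2-(3,4-dimethoxyphenyl)-5-oxotetrahydrofuran-3-carboxylate | COC(=O)[C@H]1CC(=O)O[C@@H]1c1ccc(OC)c(OC)c1 | intermediate
6 | 4-(benzyloxy)-3-methoxybenzoic acid | COc1cc(C(=O)O)ccc1OCc1ccccc1 | starting material
7 | 4-(benzyloxy)-3-methoxybenzoyl chloride | COc1cc(C(=O)Cl)ccc1OCc1ccccc1 | intermediate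
8 | methyl (2S,3S)-4-[4-(benzyloxy)-3-methoxybenzoyl]-2-(3,4-dimethoxyphenyl)-5-oxotetrahydrofuran-3-carboxylate (C-4 not defined, present as its enolate) | COC(=O)[C@@H]1[C@@H](c2ccc(OC)c(OC)c2)OC(=O)C1C(=O)c1ccc(OCc2ccccc2)c(OC)c1 | intermediate
9 | methyl (2S,3R,4R)-4-[4-(benzyloxy)-3-methoxybenzoyl]-2-(3,4-dimethoxyphenyl)-4-hydroxy-5-oxotetrahydrofuran-3-carboxylate | COC(=O)[C@@H]1[C@@H](c2ccc(OC)c(OC)c2)OC(=O)[C@]1(O)C(=O)c1ccc(OCc2ccccc2)c(OC)c1 | intermediate
10 | (2S,3R)-2-{[4-(benzyloxy)-3-methoxyphenyl](hydroxy)methyl}-3-[(S)-(3,4-dimethoxyphenyl)(hydroxy)methyl]butane-1,2,4-triol (epimers at the carbinol next to the tertiary alcohol) | OC[C@](O)(C(O)c1ccc(OCc2ccccc2)c(OC)c1)[C@H](CO)[C@H](O)c1ccc(OC)c(OC)c1 | intermediate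
11 | (1S,2R,5R,6S)-2-[4-(benzyloxy)-3-methoxyphenyl]-6-(3,4-dimethoxyphenyl)-3,7-dioxabicyclo[3.3.0]octan-1-ol | COc1cc([C@H]2OC[C@@H]3[C@@H](c4ccc(OC)c(OC)c4)OC[C@]23O)ccc1OCc1ccccc1 | intermediate
12 | (1S,2R,5R,6S)-2-[4-(benzyloxy)-3-methoxyphenyl]-6-(3,4-dimethoxyphenyl)-3,7-dioxabicyclo[3.3.0]octan-1-yl acetate | COc1cc([C@H]2OC[C@@H]3[C@@H](c4ccc(OC)c(OC)c4)OC[C@]23OC(C)=O)ccc1OCc1ccccc1 | intermediate
13 | (1S,2R,5R,6S)-6-(3,4-dimethoxyphenyl)-2-(4-hydroxy-3-methoxyphenyl)-3,7-dioxabicyclo[3.3.0]octan-1-yl acetate | COc1cc([C@H]2OC[C@@H]3[C@@H](c4ccc(OC)c(OC)c4)OC[C@]23OC(C)=O)ccc1O | target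

**Step count and risks**

Total step count: 7. Longest linear sequence: 6 steps (1, 3, 4, 5, 6, 7); step 2 is a one-step side branch.

Steps most likely to fail:

Step 1. The electron-rich aldehyde may stall at the benzoin stage. The relay may also give a poor syn:anti ratio; the anti ester would give the cis-lactone and, after step 5, material of the opposite series. The fallback sets out from 1 and comes back at 3. Compound 1 is converted with propane-1,3-dithiol and BF3·OEt2 into 2-(3,4-dimethoxyphenyl)-1,3-dithiane F1. Its 2-lithio derivative (n-BuLi, THF, −78 °C) adds 1,4 to 2 to give dimethyl 2-[2-(3,4-dimethoxyphenyl)-1,3-dithian-2-yl]butanedioate F2. MeI and CaCO3 in aqueous MeCN release 3, which is now isolated and purified. The ruthenium reduction and lactonization are then run as a separate operation (through 4), and trans-lactone 5 is freed from any cis isomer by crystallization.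

Step 3. Deprotonation at the ester α-carbon would open the lactone by β-elimination, and O-acylation or a poor facial ratio in the hydroxylation are also possible. The fallback sets out from 5 and comes back at 10. Compound 5 is hydrolysed (6 M HCl, dioxane, 60 °C) to (2S,3S)-2-(3,4-dimethoxyphenyl)-5-oxotetrahydrofuran-3-carboxylic acid F3. Its carboxylate–enolate dianion (LiN(SiMe3)2, 2.1 equiv, THF, −78 °C) is C-acylated with 7; the carboxylate shields the neighbouring C–H from deprotonation, so ring opening cannot start. After a further equivalent of base the same oxaziridine gives (2S,3R,4R)-4-[4-(benzyloxy)-3-methoxybenzoyl]-2-(3,4-dimethoxyphenyl)-4-hydroxy-5-oxotetrahydrofuran-3-carboxylic acid F4. LiAlH4 reduces F4 to 10.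

Step 5. The veratryl cation can also be trapped by the secondary benzylic hydroxyl (a 2,5-diaryltetrahydrofuran), the cation next to the tertiary alcohol can undergo a pinacol-type shift, and endo-aryl epimers can form. The fallback sets out from 10 and comes back at 13. Compound 10 is debenzylated first (H2, Pd/C, EtOAc) to (2S,3R)-3-[(S)-(3,4-dimethoxyphenyl)(hydroxy)methyl]-2-[hydroxy(4-hydroxy-3-methoxyphenyl)methyl]butane-1,2,4-triol F5. Pyridinium p-toluenesulfonate in MeCN at 40 °C then closes ring A through the p-quinone methide of the free phenol, under conditions too mild for the pinacol shift, and ring B through the veratryl cation. This gives (1S,2R,5R,6S)-6-(3,4-dimethoxyphenyl)-2-(4-hydroxy-3-methoxyphenyl)-3,7-dioxabicyclo[3.3.0]octan-1-ol F6. Exhaustive acetylation (Ac2O, 4-(dimethylamino)pyridine, pyridine, 40 °C) gives (1S,2R,5R,6S)-2-(4-acetoxy-3-methoxyphenyl)-6-(3,4-dimethoxyphenyl)-3,7-dioxabicyclo[3.3.0]octan-1-yl acetate F7. Pyrrolidine (1.1 equiv, MeCN, 0 °C) removes only the aryl acetate to give 13.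

**Further compounds**

F1 | step 1 | 2-(3,4-dimethoxyphenyl)-1,3-dithiane | COc1ccc(C2SCCCS2)cc1OC
F2 | step 1 | dimethyl 2-[2-(3,4-dimethoxyphenyl)-1,3-dithian-2-yl]butanedioate (racemic) | COC(=O)CC(C(=O)OC)C1(SCCCS1)c1ccc(OC)c(OC)c1
F3 | step 3 | (2S,3S)-2-(3,4-dimethoxyphenyl)-5-oxotetrahydrofuran-3-carboxylic acid | OC(=O)[C@H]1CC(=O)O[C@@H]1c1ccc(OC)c(OC)c1
F4 | step 3 | (2S,3R,4R)-4-[4-(benzyloxy)-3-methoxybenzoyl]-2-(3,4-dimethoxyphenyl)-4-hydroxy-5-oxotetrahydrofuran-3-carboxylic acid | OC(=O)[C@@H]1[C@@H](c2ccc(OC)c(OC)c2)OC(=O)[C@]1(O)C(=O)c1ccc(OCc2ccccc2)c(OC)c1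
F5 | step 5 | (2S,3R)-3-[(S)-(3,4-dimethoxyphenyl)(hydroxy)methyl]-2-[hydroxy(4-hydroxy-3-methoxyphenyl)methyl]butane-1,2,4-triol (epimers at the carbinol next to the tertiary alcohol) | OC[C@](O)(C(O)c1ccc(O)c(OC)c1)[C@H](CO)[C@H](O)c1ccc(OC)c(OC)c1
F6 | step 5 | (1S,2R,5R,6S)-6-(3,4-dimethoxyphenyl)-2-(4-hydroxy-3-methoxyphenyl)-3,7-dioxabicyclo[3.3.0]octan-1-ol | COc1cc([C@H]2OC[C@@H]3[C@@H](c4ccc(OC)c(OC)c4)OC[C@]23O)ccc1O
F7 | step 5 | (1S,2R,5R,6S)-2-(4-acetoxy-3-methoxyphenyl)-6-(3,4-dimethoxyphenyl)-3,7-dioxabicyclo[3.3.0]octan-1-yl acetate | COc1cc([C@H]2OC[C@@H]3[C@@H](c4ccc(OC)c(OC)c4)OC[C@]23OC(C)=O)ccc1OC(C)=O
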